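The route rests on cutting the C4–C4a bond of the 4'-methoxyflavone (flavone 1): its ring C is closed by intramolecular Friedel–Crafts acylation of a (Z)-3-aryloxy-3-(4-methoxyphenyl)acrylic acid whose aryl group is ring A, already joined through its C8 oxygen to C4' of complete, benzyl-protected flavone 2. The step exploits the position of O1 on C8a of ring A: of the two carbons ortho to C8a, C8 carries the diaryl ether oxygen and only C4a is free, so the acyl arm hanging from O1 can close ring C in one operation with the 8-O linkage fixed and no 6-O isomer possible. Hydrogenolysis of three benzyl ethers then gives the target.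

Key step: step 11

Remarks on the chemistry: the target has no stereocentre, so the only stereochemical elements in the route are the alkene geometries of 10, 14, 15 and 16. The diaryl ether is made on 4-fluorobenzaldehyde, where a para formyl group activates fluoride, and flavone 2 is then grown from that aldehyde. The 5-oxygen of flavone 2 is kept as a benzyl ether so that only one phenol is present when the propiolate is added.

Step 1
Reactants: 1 2,4,6-trihydroxybenzaldehyde
Product: 2 2,4-bis(benzyloxy)-6-hydroxybenzaldehyde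
Conditions: BnBr (2.0 equiv), K2CO3, DMF, 0 °C to rt
Reagents that add atoms: benzyl bromide, BrCc1ccccc1
Why: Williamson etherification in which the 4-OH and one ortho OH are alkylated while the remaining ortho OH, hydrogen-bonded to the formyl group, stays free when two equivalents of bromide are used.

Step 2
Reactants: 2 2,4-bis(benzyloxy)-6-hydroxybenzaldehyde
Product: 3 2,4-bis(benzyloxy)-6-(methoxymethoxy)benzaldehyde
Conditions: NaH, DMF, 0 °C; then MOMCl, 0 °C to rt
Reagents that add atoms: chloromethyl methyl ether (MOMCl), COCCl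
Why: O-alkylation of the sodium phenoxide (MOM protection) masks the oxygen that later becomes O1 of flavone 1 with an acetal that can be removed without touching benzyl ethers.

Step 3
Reactants: 3 2,4-bis(benzyloxy)-6-(methoxymethoxy)benzaldehyde
Product: 5 2,4-bis(benzyloxy)-6-(methoxymethoxy)phenol, via aryl formate 4 (not isolated)
Conditions: mCPBA (1.2 equiv), CH2Cl2, 0 °C to rt; aq. Na2S2O3 wash; then K2CO3 (cat.), MeOH, rt, under argon
Reagents that add atoms: meta-chloroperoxybenzoic acid (mCPBA), OOC(=O)c1cccc(Cl)c1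
Why: Baeyer–Villiger (Dakin-type) oxidation, in which the electron-rich 2,4,6-trioxygenated aryl group migrates in preference to hydrogen, followed by mild methanolysis of the formate to release the phenol.

Step 4
Reactants: 5 2,4-bis(benzyloxy)-6-(methoxymethoxy)phenol; 6 4-fluorobenzaldehyde
Product: 7 4-[2,4-bis(benzyloxy)-6-(methoxymethoxy)phenoxy]benzaldehyde
Conditions: K2CO3, DMF, 110 °C, under N2
Reagents that add atoms: none
Why: Nucleophilic aromatic substitution (addition–elimination through a Meisenheimer complex) in which the para formyl group activates fluoride toward the 2,6-dioxygenated phenoxide.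

Step 5
Reactants: 8 2',6'-dihydroxy-4'-methoxyacetophenone
Product: 9 1-[2-(benzyloxy)-6-hydroxy-4-methoxyphenyl]ethan-1-one
Conditions: BnBr (1.05 equiv), K2CO3, acetone, reflux
Reagents that add atoms: benzyl bromide, BrCc1ccccc1
Why: Williamson mono-etherification of a symmetrical ketone, after which the remaining OH is locked in a hydrogen bond to the acetyl group and resists a second alkylation.

Step 6
Reactants: 9 1-[2-(benzyloxy)-6-hydroxy-4-methoxyphenyl]ethan-1-one; 7 4-[2,4-bis(benzyloxy)-6-(methoxymethoxy)phenoxy]benzaldehyde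
Product: 10 (E)-1-[2-(benzyloxy)-6-hydroxy-4-methoxyphenyl]-3-{4-[2,4-bis(benzyloxy)-6-(methoxymethoxy)phenoxy]phenyl}prop-2-en-1-one
Conditions: KOH (50% aq.), EtOH–THF, rt
Reagents that add atoms: none
Why: Claisen–Schmidt condensation (aldol addition then E1cB dehydration) should give the conjugated E enone as the thermodynamic alkene, and the acetal, benzyl ethers and diaryl ether are inert to hydroxide.

Step 7
Reactants: 10 (E)-1-[2-(benzyloxy)-6-hydroxy-4-methoxyphenyl]-3-{4-[2,4-bis(benzyloxy)-6-(methoxymethoxy)phenoxy]phenyl}prop-2-en-1-one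
Product: 11 5-(benzyloxy)-2-{4-[2,4-bis(benzyloxy)-6-(methoxymethoxy)phenoxy]phenyl}-7-methoxy-4H-chromen-4-one
Conditions: I2 (10 mol%), DMSO, 120 °C; aq. Na2S2O3 work-up
Reagents that add atoms: none
Why: Iodine-catalysed oxidative cyclisation of a 2'-hydroxychalcone, in which iodine activates the enone alkene, the phenol oxygen closes 6-endo onto the β-carbon and loss of HI (reoxidised to I2 by DMSO) gives the chromone, while any acetal cleaved in passing is harmless because step 8 removes it on purpose.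

Step 8
Reactants: 11 5-(benzyloxy)-2-{4-[2,4-bis(benzyloxy)-6-(methoxymethoxy)phenoxy]phenyl}-7-methoxy-4H-chromen-4-one
Product: 12 5-(benzyloxy)-2-{4-[2,4-bis(benzyloxy)-6-hydroxyphenoxy]phenyl}-7-methoxy-4H-chromen-4-one
Conditions: 2 M HCl, MeOH–THF, 45 °C
Reagents that add atoms: none
Why: Acid-catalysed acetal methanolysis (MOM removal) frees the phenol ortho to the diaryl ether, while benzyl and methyl aryl ethers are stable to dilute HCl at this temperature.

Step 9
Reactants: 12 5-(benzyloxy)-2-{4-[2,4-bis(benzyloxy)-6-hydroxyphenoxy]phenyl}-7-methoxy-4H-chromen-4-one; 13 methyl 3-(4-methoxyphenyl)propiolate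
Product: 14 methyl (Z)-3-{3,5-bis(benzyloxy)-2-[4-(5-(benzyloxy)-7-methoxy-4-oxo-4H-chromen-2-yl)phenoxy]phenoxy}-3-(4-methoxyphenyl)acrylate (aryloxy group cis to the ester)
Conditions: K2CO3, DMF, 80 °C
Reagents that add atoms: none
Why: Base-mediated oxa-Michael addition of the only phenoxide present to the aryl-bearing β-carbon of the alkynoate, where anti protonation of the vinyl anion places the aryloxy group cis to the ester and so sets the Z alkene.

Step 10
Reactants: 14 methyl (Z)-3-{3,5-bis(benzyloxy)-2-[4-(5-(benzyloxy)-7-methoxy-4-oxo-4H-chromen-2-yl)phenoxy]phenoxy}-3-(4-methoxyphenyl)acrylate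
Product: 15 (Z)-3-{3,5-bis(benzyloxy)-2-[4-(5-(benzyloxy)-7-methoxy-4-oxo-4H-chromen-2-yl)phenoxy]phenoxy}-3-(4-methoxyphenyl)acrylic acid
Conditions: LiOH·H2O, THF–MeOH–H2O, rt; then 1 M HCl to pH 3
Reagents that add atoms: lithium hydroxide, [Li+].[OH-]
Why: Ester saponification (acyl–oxygen cleavage) at ambient temperature is mild enough to leave the aryl vinyl ether and the chromone of flavone 2 intact, and acidification gives the free acid.

Step 11
Reactants: 15 (Z)-3-{3,5-bis(benzyloxy)-2-[4-(5-(benzyloxy)-7-methoxy-4-oxo-4H-chromen-2-yl)phenoxy]phenoxy}-3-(4-methoxyphenyl)acrylic acid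
Product: 17 5,7-bis(benzyloxy)-8-{4-[5-(benzyloxy)-7-methoxy-4-oxo-4H-chromen-2-yl]phenoxy}-2-(4-methoxyphenyl)-4H-chromen-4-one, via mixed trifluoroacetic anhydride 16 (not isolated)
Conditions: (CF3CO)2O (3 equiv), CH2Cl2, 0 °C to rt; aq. NaHCO3 work-up
Reagents that add atoms: none
Why: Trifluoroacetic anhydride converts the acid into mixed anhydride 16, which ionises to an acylium ion that the Z alkene holds next to ring A; C4a attacks it in an electrophilic aromatic substitution and loss of the C4a proton rearomatises ring A. The closest known reaction type is the Ruhemann flavone synthesis, the intramolecular Friedel–Crafts acylation of a β-aryloxycinnamic acid. Ring C, a six-membered pyranone, is closed by C4–C4a bond formation in a 6-exo attack on the acyl carbon (exo-trig on the anhydride carbonyl, exo-dig on the free acylium). No stereocentre is formed. The step needs regioselectivity for C4a and chemoselectivity over intermolecular acylation: the tether from O1 reaches only the carbons ortho to C8a, C8 is occupied by the diaryl ether oxygen and the very nucleophilic C6 between the two benzyloxy groups is out of reach, while C4a is activated by O1 (ortho), the 5-benzyloxy group (ortho) and the 7-benzyloxy group (para), so closure should outrun trifluoroacetylation without any strong protic or Lewis acid that would strip benzyl ethers. Any E acid present should funnel into the same product, because reversible α-protonation of the push–pull enol ether by the trifluoroacetic acid formed allows rotation to the Z form.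

Step 12
Reactants: 17 5,7-bis(benzyloxy)-8-{4-[5-(benzyloxy)-7-methoxy-4-oxo-4H-chromen-2-yl]phenoxy}-2-(4-methoxyphenyl)-4H-chromen-4-one
Product: 18 5,7-dihydroxy-8-[4-(5-hydroxy-7-methoxy-4-oxo-4H-chromen-2-yl)phenoxy]-2-(4-methoxyphenyl)-4H-chromen-4-one
Conditions: H2 (1 atm), 10% Pd/C, THF–MeOH, rt
Reagents that add atoms: none
Why: Catalytic hydrogenolysis of the three benzyl aryl ethers under neutral conditions avoids the acid that could open ring C and scramble the 8-O linkage (Wessely–Moser rearrangement), and should leave the methyl ethers, the diaryl ether and both chromone C2=C3 bonds untouched at balloon pressure.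

Compound list
1 | 2,4,6-trihydroxybenzaldehyde | O=Cc1c(O)cc(O)cc1O | starting material
2 | 2,4-bis(benzyloxy)-6-hydroxybenzaldehyde | O=Cc1c(O)cc(OCc2ccccc2)cc1OCc1ccccc1 | intermediate
3 | 2,4-bis(benzyloxy)-6-(methoxymethoxy)benzaldehyde | O=Cc1c(OCOC)cc(OCc2ccccc2)cc1OCc1ccccc1 | intermediate
4 | 2,4-bis(benzyloxy)-6-(methoxymethoxy)phenyl formate | O=COc1c(OCOC)cc(OCc2ccccc2)cc1OCc1ccccc1 | intermediate
5 | 2,4-bis(benzyloxy)-6-(methoxymethoxy)phenol | Oc1c(OCOC)cc(OCc2ccccc2)cc1OCc1ccccc1 | intermediate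
6 | 4-fluorobenzaldehyde | O=Cc1ccc(F)cc1 | starting material
7 | 4-[2,4-bis(benzyloxy)-6-(methoxymethoxy)phenoxy]benzaldehyde | O=Cc1ccc(Oc2c(OCOC)cc(OCc3ccccc3)cc2OCc2ccccc2)cc1 | intermediate
8 | 2',6'-dihydroxy-4'-methoxyacetophenone | CC(=O)c1c(O)cc(OC)cc1O | starting material
9 | 1-[2-(benzyloxy)-6-hydroxy-4-methoxyphenyl]ethan-1-one | CC(=O)c1c(O)cc(OC)cc1OCc1ccccc1 | intermediate
10 | (E)-1-[2-(benzyloxy)-6-hydroxy-4-methoxyphenyl]-3-{4-[2,4-bis(benzyloxy)-6-(methoxymethoxy)phenoxy]phenyl}prop-2-en-1-one | COCOc1cc(OCc2ccccc2)cc(OCc2ccccc2)c1Oc1ccc(/C=C/C(=O)c2c(O)cc(OC)cc2OCc2ccccc2)cc1 | intermediate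
11 | 5-(benzyloxy)-2-{4-[2,4-bis(benzyloxy)-6-(methoxymethoxy)phenoxy]phenyl}-7-methoxy-4H-chromen-4-one | COCOc1cc(OCc2ccccc2)cc(OCc2ccccc2)c1Oc1ccc(-c2cc(=O)c3c(OCc4ccccc4)cc(OC)cc3o2)cc1 | intermediate
12 | 5-(benzyloxy)-2-{4-[2,4-bis(benzyloxy)-6-hydroxyphenoxy]phenyl}-7-methoxy-4H-chromen-4-one | Oc1cc(OCc2ccccc2)cc(OCc2ccccc2)c1Oc1ccc(-c2cc(=O)c3c(OCc4ccccc4)cc(OC)cc3o2)cc1 | intermediate
13 | methyl 3-(4-methoxyphenyl)propiolate | COC(=O)C#Cc1ccc(OC)cc1 | starting material
14 | methyl (Z)-3-{3,5-bis(benzyloxy)-2-[4-(5-(benzyloxy)-7-methoxy-4-oxo-4H-chromen-2-yl)phenoxy]phenoxy}-3-(4-methoxyphenyl)acrylate | COC(=O)/C=C(\Oc1cc(OCc2ccccc2)cc(OCc2ccccc2)c1Oc1ccc(-c2cc(=O)c3c(OCc4ccccc4)cc(OC)cc3o2)cc1)c1ccc(OC)cc1 | intermediate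
15 | (Z)-3-{3,5-bis(benzyloxy)-2-[4-(5-(benzyloxy)-7-methoxy-4-oxo-4H-chromen-2-yl)phenoxy]phenoxy}-3-(4-methoxyphenyl)acrylic acid | O=C(O)/C=C(\Oc1cc(OCc2ccccc2)cc(OCc2ccccc2)c1Oc1ccc(-c2cc(=O)c3c(OCc4ccccc4)cc(OC)cc3o2)cc1)c1ccc(OC)cc1 | intermediate
16 | (Z)-3-{3,5-bis(benzyloxy)-2-[4-(5-(benzyloxy)-7-methoxy-4-oxo-4H-chromen-2-yl)phenoxy]phenoxy}-3-(4-methoxyphenyl)acryloyl trifluoroacetate (mixed anhydride) | O=C(OC(=O)C(F)(F)F)/C=C(\Oc1cc(OCc2ccccc2)cc(OCc2ccccc2)c1Oc1ccc(-c2cc(=O)c3c(OCc4ccccc4)cc(OC)cc3o2)cc1)c1ccc(OC)cc1 | intermediate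
17 | 5,7-bis(benzyloxy)-8-{4-[5-(benzyloxy)-7-methoxy-4-oxo-4H-chromen-2-yl]phenoxy}-2-(4-methoxyphenyl)-4H-chromen-4-one | COc1ccc(-c2cc(=O)c3c(OCc4ccccc4)cc(OCc4ccccc4)c(Oc4ccc(-c5cc(=O)c6c(OCc7ccccc7)cc(OC)cc6o5)cc4)c3o2)cc1 | intermediate
18 | 5,7-dihydroxy-8-[4-(5-hydroxy-7-methoxy-4-oxo-4H-chromen-2-yl)phenoxy]-2-(4-methoxyphenyl)-4H-chromen-4-one | COc1ccc(-c2cc(=O)c3c(O)cc(O)c(Oc4ccc(-c5cc(=O)c6c(O)cc(OC)cc6o5)cc4)c3o2)cc1 | target

Total step count: 12. Longest linear sequence: 11 steps (steps 1–4 and 6–12, from 1); step 5 prepares the side branch.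

Steps most likely to fail

Step 11. The closure may stall on the full substrate: the activated acid can be used up by acid-driven loss or migration of benzyl groups and by acylation of the basic pyranone carbonyl of flavone 2, and the large molecule may react sluggishly. The fallback sets out from 7 and comes back at 17, closing ring C of flavone 1 before flavone 2 exists. Acetal cleavage of 7 (HCl, MeOH–THF, aqueous work-up) should give 4-[2,4-bis(benzyloxy)-6-hydroxyphenoxy]benzaldehyde F1. Addition of F1 to propiolate 13 (K2CO3, DMF) should give methyl (Z)-3-[3,5-bis(benzyloxy)-2-(4-formylphenoxy)phenoxy]-3-(4-methoxyphenyl)acrylate F2. Saponification (LiOH) should give (Z)-3-[3,5-bis(benzyloxy)-2-(4-formylphenoxy)phenoxy]-3-(4-methoxyphenyl)acrylic acid F3. The same tether-controlled acylation on this small, soluble substrate (trifluoroacetic anhydride, CH2Cl2) should give 4-{[5,7-bis(benzyloxy)-2-(4-methoxyphenyl)-4-oxo-4H-chromen-8-yl]oxy}benzaldehyde F4. Claisen–Schmidt condensation of F4 with ketone 9 (KOH, EtOH–THF) should give (E)-5,7-bis(benzyloxy)-8-{4-[3-(2-(benzyloxy)-6-hydroxy-4-methoxyphenyl)-3-oxoprop-1-en-1-yl]phenoxy}-2-(4-methoxyphenyl)-4H-chromen-4-one F5, and iodine-catalysed oxidative cyclisation in DMSO should deliver 17.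

Step 9. Conjugate addition of the hindered phenoxide to an alkynoate deactivated by its donor aryl group may be slow or reversible, or may be diverted into attack on the chromone. The fallback sets out from 12 and comes back at 15, using a more electrophilic acceptor and a later oxidation. Phenol 12 and commercial 3-(4-methoxyphenyl)propiolaldehyde (O=CC#Cc1ccc(OC)cc1) with Et3N in CH2Cl2 at rt should give (Z)-3-{3,5-bis(benzyloxy)-2-[4-(5-(benzyloxy)-7-methoxy-4-oxo-4H-chromen-2-yl)phenoxy]phenoxy}-3-(4-methoxyphenyl)acrylaldehyde F6. Pinnick oxidation (NaClO2, NaH2PO4, 2-methyl-2-butene, t-BuOH–THF–H2O) should then give acid 15 directly, bypassing ester 14 and the saponification.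

Step 7. The iodine/DMSO couple may iodinate the tetraoxygenated ring, strip the acetal or the peri benzyl ether unevenly, or stop at the flavanone. The fallback sets out from 7 (with 9) and comes back at 12, building flavone 2 without an oxidative ring closure by the Baker–Venkataraman sequence. Pinnick oxidation of 7 should give 4-[2,4-bis(benzyloxy)-6-(methoxymethoxy)phenoxy]benzoic acid F7. Esterification with the phenol of 9 (EDC·HCl, DMAP, CH2Cl2) should give 2-acetyl-3-(benzyloxy)-5-methoxyphenyl 4-[2,4-bis(benzyloxy)-6-(methoxymethoxy)phenoxy]benzoate F8. Base-induced acyl migration (KOH, pyridine, 50 °C) should give 1-[2-(benzyloxy)-6-hydroxy-4-methoxyphenyl]-3-{4-[2,4-bis(benzyloxy)-6-(methoxymethoxy)phenoxy]phenyl}propane-1,3-dione F9. HCl in MeOH at 60 °C should cyclodehydrate F9 and cleave its acetal in one operation to give phenol 12.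

Further compounds
F1 | step 11 | 4-[2,4-bis(benzyloxy)-6-hydroxyphenoxy]benzaldehyde | O=Cc1ccc(Oc2c(O)cc(OCc3ccccc3)cc2OCc2ccccc2)cc1
F2 | step 11 | methyl (Z)-3-[3,5-bis(benzyloxy)-2-(4-formylphenoxy)phenoxy]-3-(4-methoxyphenyl)acrylate | COC(=O)/C=C(\Oc1cc(OCc2ccccc2)cc(OCc2ccccc2)c1Oc1ccc(C=O)cc1)c1ccc(OC)cc1
F3 | step 11 | (Z)-3-[3,5-bis(benzyloxy)-2-(4-formylphenoxy)phenoxy]-3-(4-methoxyphenyl)acrylic acid | O=C(O)/C=C(\Oc1cc(OCc2ccccc2)cc(OCc2ccccc2)c1Oc1ccc(C=O)cc1)c1ccc(OC)cc1
F4 | step 11 | 4-{[5,7-bis(benzyloxy)-2-(4-methoxyphenyl)-4-oxo-4H-chromen-8-yl]oxy}benzaldehyde | COc1ccc(-c2cc(=O)c3c(OCc4ccccc4)cc(OCc4ccccc4)c(Oc4ccc(C=O)cc4)c3o2)cc1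
F5 | step 11 | (E)-5,7-bis(benzyloxy)-8-{4-[3-(2-(benzyloxy)-6-hydroxy-4-methoxyphenyl)-3-oxoprop-1-en-1-yl]phenoxy}-2-(4-methoxyphenyl)-4H-chromen-4-one | COc1ccc(-c2cc(=O)c3c(OCc4ccccc4)cc(OCc4ccccc4)c(Oc4ccc(/C=C/C(=O)c5c(O)cc(OC)cc5OCc5ccccc5)cc4)c3o2)cc1
F6 | step 9 | (Z)-3-{3,5-bis(benzyloxy)-2-[4-(5-(benzyloxy)-7-methoxy-4-oxo-4H-chromen-2-yl)phenoxy]phenoxy}-3-(4-methoxyphenyl)acrylaldehyde | O=C/C=C(\Oc1cc(OCc2ccccc2)cc(OCc2ccccc2)c1Oc1ccc(-c2cc(=O)c3c(OCc4ccccc4)cc(OC)cc3o2)cc1)c1ccc(OC)cc1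
F7 | step 7 | 4-[2,4-bis(benzyloxy)-6-(methoxymethoxy)phenoxy]benzoic acid | O=C(O)c1ccc(Oc2c(OCOC)cc(OCc3ccccc3)cc2OCc2ccccc2)cc1
F8 | step 7 | 2-acetyl-3-(benzyloxy)-5-methoxyphenyl 4-[2,4-bis(benzyloxy)-6-(methoxymethoxy)phenoxy]benzoate | CC(=O)c1c(OC(=O)c2ccc(Oc3c(OCOC)cc(OCc4ccccc4)cc3OCc3ccccc3)cc2)cc(OC)cc1OCc1ccccc1
F9 | step 7 | 1-[2-(benzyloxy)-6-hydroxy-4-methoxyphenyl]-3-{4-[2,4-bis(benzyloxy)-6-(methoxymethoxy)phenoxy]phenyl}propane-1,3-dione | O=C(CC(=O)c1c(O)cc(OC)cc1OCc1ccccc1)c1ccc(Oc2c(OCOC)cc(OCc3ccccc3)cc2OCc2ccccc2)cc1
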